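The easy mistake is to take J for an end point, yet in cedar cJ falls from 0.04738 M at 22 s to 0.03642 M at 200 s. So what ash holds depends on making J and on losing it.

| flask | G | L | time |
|---|---|---|---|
| alder | 0.0500 M | 0.150 M |  |
| maple | 0.0250 M | 0.150 M |  |
| cedar | 0.0500 M | 0.450 M |  |
| ash | 0.00770 M | 0.150 M | 200 s |

| run | time / s | [J] / M |
|---|---|---|
| alder run | 7.2 | 0.00676 |
| alder run | 22 | 0.01678 |
| alder run | 42 | 0.02477 |
| alder run | 66 | 0.03145 |
| alder run | 94 | 0.03588 |
| alder run | 130 | 0.03998 |
| alder run | 160 | 0.04164 |
| alder run | 200 | 0.04257 |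
| maple run | 7.2 | 0.00340 |
| maple run | 22 | 0.00900 |
| maple run | 42 | 0.01327 |
| maple run | 66 | 0.01711 |
| maple run | 94 | 0.01948 |
| maple run | 130 | 0.02097 |
| maple run | 160 | 0.02158 |
| maple run | 200 | 0.02176 |
| cedar run | 7.2 | 0.03534 |
| cedar run | 22 | 0.04738 |
| cedar run | 42 | 0.04698 |
| cedar run | 66 | 0.04577 |
| cedar run | 94 | 0.04357 |
| cedar run | 130 | 0.04094 |
| cedar run | 160 | 0.03922 |
| cedar run | 200 | 0.03642 |

(scatter of a reading: 2 × 10⁻⁴ M)

- Overall: G + L -> J.
- Constant volume, constant temperature.
- An order is taken over about fifteen percent of the charge, up and down.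

- order of the initial rate in [L], near the charge of the alder run, the rate being that where two percent of its G are J
- order of the initial rate in [G], near the charge of the alder run, the rate being that where two percent of its G are J (one fixed amount of J, the same in the runs compared)
- J in the ash run at 200 s, as a share of the G charged

I read a make constant from each first reading, as the logarithm of G charged over G left, per unit time. Alder gives 0.0202 /s, maple 0.0203 /s and cedar 0.170 /s. Maple, with half of alder's G, matches alder, so I take order one in G. Against the mean cL of that first interval, cedar gives order 1.97 in L. With order two, alder gives km = 0.938 /M²/s.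

I assume J is lost at a rate kl·cL·cJ. Cedar's fall from 42 s to 200 s, at a cL near 0.400 M, gives kl = 0.00403 /M/s.

Dividing the loss rate by the make rate km·cL·cL·cG cancels time and leaves ρ·cJ/cG. Here ρ = kl/(km·cL) is the loss ratio, a selectivity factor. In ash, G is the limiting reagent, with 0.00770 M against 0.150 M of L, so I hold cL at 0.142 M, which makes G pseudo-first-order. Then ρ is 0.0302, and G left is the share x = exp(−km·cL·cL·t), here 3.80 in the exponent's size. The share of J is x to the power ρ, less x, over 1 − ρ: 89.6%.

The forecast gives 1.95, 1 and 88%, on this ground: “J decays further, roughly in proportion to L”.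

The flask gives 2.0, 1.0 and 89.4%.

    G + 2 L → J + L (0.9260 /M²/s)
    J + L → E (0.004100 /M/s)

At equal J made, cedar's rate is 9.1 times alder's, with 3.00 times its cL. In ash, my reckoning with the loss ratio of 0.0302 gives 89.6%, and the flask gives 89.4%. In maple, the same reckoning at a cL of 0.125 M gives a ratio of 0.0343. With 2.93 in the exponent, J comes to 88.1% of the G charged at 200 s, and the reading there is 87.0%.

Readings and results were generated by integration on assumed constants; the scatter is artificial.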